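The earlier runs and the new flask were computed on assumed constants.

Two chemists disagree about G. The flasks, the earlier readings and the question come first.

the same everywhere: E 10 mM

|  | G | D | remark | time |
|---|---|---|---|---|
| alpha | 3.7 mM | 25 mM | run made earlier |  |
| zeta | 62 mM | 25 mM | run made earlier |  |
| blue | 5.00 mM | 25.0 mM |  | 2.5 d |
| amber | 10.0 mM | 25.0 mM |  | 2.5 d |
| grey | 20.0 mM | 25.0 mM |  | 2.5 d |
| teal | 40.0 mM | 25.0 mM |  | 2.5 d |
| ochre | 80.0 mM | 25.0 mM |  | 2.5 d |

| run | time / h | X / % |
|---|---|---|
| alpha | 2.50 | 2.0 |
| alpha | 6.00 | 0.7 |
| alpha | 12.0 | 1.3 |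
| alpha | 20.0 | 5.7 |
| alpha | 25.0 | 10.0 |
| alpha | 30.0 | 9.9 |
| alpha | 40.0 | 14.9 |
| zeta | 6.00 | 3.3 |
| zeta | 12.0 | 13.5 |
| zeta | 20.0 | 23.7 |
| zeta | 25.0 | 28.8 |
| zeta | 30.0 | 33.1 |
| zeta | 40.0 | 38.0 |

(standard deviation of a reading: 1 percentage point)

- "hardly changes" means that all values lie within two and a half points (for a concentration: within two and a half percent of the largest)
- a step back or a flat step of under half a point counts as no turn

- amount of X at the end, in percent of the E charged for blue, amber, grey, teal, ochre, in this order
- the course of these numbers from the first flask to the last (hardly changes / falls all the way / rises, then falls / rises all the way / falls, then rises)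

The first chemist treats G as the limiting reagent and reckons one number for each flask, the ceiling of G: the G charged over the E charged, in percent, which is the X a flask can reach if each X takes one G and one E. For blue this gives 50.0%, and for amber 100%. Once the ceiling reaches 100%, the E charged becomes the cap instead. Her row therefore climbs from blue to amber and then stays level, with no fall in it. Alpha does not contradict her, since its ceiling is 37.0% and its last reading, at 40.0 h, is 14.9%.

The second chemist looks at zeta instead. Its ceiling is 620%, far above the 38.0% of its last reading, so the ceiling gives zeta no reason to slow. Yet zeta gained 10 percentage points from 12.0 h to 20.0 h, more than the 4.9 points it gained from 30.0 h to 40.0 h. Moreover, a charge of G 16.8 times alpha's gave, at the last reading, X 2.55 times alpha's. So the second chemist expects a loss that grows with G, and she made the forecast: 28%, 38%, 46%, 47%, 43%, a course that rises, then falls. Her ground for the middle is “Middle flasks are neither short of G nor burnt out as quickly, so I expect a modest maximum”. Here the two differ, since the first chemist's row has no fall.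

The flasks give 30.8%, 49.9%, 62.2%, 52.5%, 32.3%, so the course is the forecast's, rises, then falls, and the row turns near 21 mM of G with X at 62.3%. In ochre, at 2.50 d, D is down to 0.025% of its charge while 68% of the E stands unused.

    E + D → J (k = 2.47 M⁻¹ h⁻¹)
    D + G → Q (k = 2.00 M⁻¹ h⁻¹)
    J + Q → X (k = 6.12 M⁻¹ h⁻¹)
    G → Z (k = 3.60 × 10⁻⁵ h⁻¹)

The first chemist's ceiling comes into its own in blue and amber, given time. Blue at the asked time stands at 30.8% against its ceiling of 50.0%, but at 25.0 d its X is 49.9%, level with that ceiling, with G at 0%. Amber, with a ceiling of 100%, holds 96.4% of X at 25.0 d.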